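**Plan**
1. Retrosynthesis (all ten phenols as benzyl ethers): ring B, the dihydrobenzofuran whose C3 carries the ring-D aryl group and whose C4 carries C3 of ring C, is cut at O1–C2 and C2–C3, then at the bond from C3 to C4 of ring D.
2. Enabling feature: O1 sits on C7a, ortho to C3a, and C3 is a benzylic CH with only aryl neighbours. Ring B is therefore a latent ortho-quinone methide (O1=C7a, C3a=C3) plus a one-carbon benzylidene unit (C2 with its 4-oxyphenyl group).
3. Rings C and D are the same 2,3-diaryl-4-substituted-6-oxy-dihydrobenzofuran, so one bromide core 12 serves twice: directly as the ring-D aryllithium, and after elaboration as the ring-B/ring-C salicylaldehyde carbonate 22.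
4. Forward order: core ring (C and D) by Rh-carbene C–H insertion, (E)-stilbene by Horner–Wadsworth–Emmons olefination, ring B last in one flask (aryllithium addition, ortho-quinone methide formation, [4+1] annulation with a chiral sulfonium ylide), then global debenzylation.
5. Stereochemistry: C3 of rings C and D from the chiral Rh catalyst, C2 by acid equilibration to trans. C2 of ring B from the isothiocineole-derived ylide, C3 of ring B from anti addition followed by closure with inversion. Alkene geometry from the olefination.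

Key step: step 17

Assumption: Rh2(R-PTAD)4 is taken to deliver the (3R) centre of 11, and the ylide of the (1R,4R,5R)-sulfide the (2S) centre of ring B; both senses are assigned by analogy with simpler substrates, and if one is reversed the mirror-image catalyst or sulfide is used without other change.

**Step 1**
Reactants: 1 1,3-bis(benzyloxy)-5-bromobenzene
Product: 2 2,4-bis(benzyloxy)-6-bromobenzaldehyde
Conditions: POCl3, DMF, 80 °C; then aq NaOAc
Reagents that add atoms: N,N-dimethylformamide CN(C)C=O; water O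
Why: Vilsmeier–Haack formylation, in which the chloroiminium ion should attack para to one benzyloxy group at the position next to bromine, not the more crowded position between the two ethers.

**Step 2**
Reactants: 2 2,4-bis(benzyloxy)-6-bromobenzaldehyde
Product: 3 4-(benzyloxy)-2-bromo-6-hydroxybenzaldehyde
Conditions: MgBr2·OEt2 (3 equiv), toluene–Et2O, 80 °C; aq HCl
Reagents that add atoms: none
Why: Chelation-controlled ether cleavage, in which MgBr2 held between the aldehyde oxygen and the ortho ether oxygen delivers bromide to that benzyl group only, so the para ether is kept.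

**Step 3**
Reactants: 3 4-(benzyloxy)-2-bromo-6-hydroxybenzaldehyde; 4 4-(benzyloxy)benzyl bromide
Product: 5 4-(benzyloxy)-2-{[4-(benzyloxy)phenyl]methoxy}-6-bromobenzaldehyde
Conditions: K2CO3, DMF, 60 °C
Reagents that add atoms: none
Why: Williamson ether synthesis of the phenoxide with a benzylic bromide, the aryl bromide being inert.

**Step 4**
Reactants: 5 ether aldehyde; 1 1,3-bis(benzyloxy)-5-bromobenzene
Product: 7 racemic diaryl carbinol, via Grignard reagent 6 (not isolated)
Conditions: 1, Mg, THF, 40 °C; then 5, THF, 0 °C; aq NH4Cl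
Reagents that add atoms: none
Why: Grignard addition to the aldehyde, which is faster than any exchange with the aryl bromide; the carbinol centre is racemic and is removed in step 5.

**Step 5**
Reactants: 7 racemic diaryl carbinol
Product: 8 diaryl ketone
Conditions: Dess–Martin periodinane, NaHCO3, CH2Cl2, 0 °C to rt
Reagents that add atoms: none
Why: Dess–Martin oxidation of a doubly benzylic alcohol under buffered conditions that leave benzyl ethers and the aryl bromide untouched.

**Step 6**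
Reactants: 8 diaryl ketone
Product: 9 hydrazone of 8
Conditions: N2H4·H2O (excess), AcOH (cat.), EtOH, 90 °C (sealed)
Reagents that add atoms: hydrazine NN
Why: Acid-catalysed hydrazone condensation, forced with excess hydrazine because the carbonyl group is flanked by an ether and a bromine.

**Step 7**
Reactants: 9 hydrazone of 8
Product: 11 (2S,3R)-cis-dihydrobenzofuran bromide, via diaryldiazomethane 10 (not isolated)
Conditions: MnO2, CH2Cl2, 0 °C; filter; Rh2(R-PTAD)4 (dirhodium tetrakis[(R)-(1-adamantyl)(phthalimido)acetate], 1 mol %), CH2Cl2, −20 °C to rt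
Reagents that add atoms: none
Why: MnO2 dehydrogenates the hydrazone to the diazo compound, whose donor/donor Rh carbene should insert into the ArO–CH2–Ar C–H bond (1,5-insertion) in a concerted step that gives the cis ring, with C3 fixed by the chiral carboxylate ligands.

**Step 8**
Reactants: 11 (2S,3R)-cis-dihydrobenzofuran bromide
Product: 12 (2R,3R)-trans-dihydrobenzofuran bromide
Conditions: CF3CO2H, CH2Cl2, 0 °C
Reagents that add atoms: none
Why: Acid-mediated C2 epimerisation, in which reversible heterolysis of the O1–C2 bond to the 4-(benzyloxy)benzyl cation and reclosure should give the more stable trans ring while C3 is untouched.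

**Step 9**
Reactants: 12 (2R,3R)-trans-dihydrobenzofuran bromide
Product: 14 (2R,3R)-dihydrobenzofuran-4-carbaldehyde, via arylmagnesium bromide 13 (not isolated)
Conditions: Mg turnings, LiCl, THF, rt to 40 °C; then DMF, 0 °C to rt; aq NH4Cl
Reagents that add atoms: N,N-dimethylformamide CN(C)C=O
Why: LiCl-assisted magnesium insertion into the aryl C–Br bond followed by Bouveault formylation of the arylmagnesium bromide with DMF, which tolerates the benzyl ethers and involves no stereocentre.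

**Step 10**
Reactants: 14 (2R,3R)-dihydrobenzofuran-4-carbaldehyde
Product: 15 bromo aldehyde (bromine at C2 of the 3,5-bis(benzyloxy)phenyl ring)
Conditions: NBS (1.0 equiv), CH2Cl2, −20 to 0 °C, dark
Reagents that add atoms: N-bromosuccinimide O=C1CCC(=O)N1Br
Why: Electrophilic aromatic bromination, which should occur on the 3,5-bis(benzyloxy)phenyl ring (the most electron-rich ring once the benzofuran ring carries the formyl group), para to one ether and next to the ring junction.

**Step 11**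
Reactants: 16 3,4-bis(benzyloxy)benzyl chloride
Product: 17 diethyl {[3,4-bis(benzyloxy)phenyl]methyl}phosphonate
Conditions: P(OEt)3, neat, 140 °C
Reagents that add atoms: triethyl phosphite CCOP(OCC)OCC
Why: Michaelis–Arbuzov reaction of a benzylic chloride.

**Step 12**
Reactants: 15 bromo aldehyde; 17 phosphonate
Product: 18 (E)-stilbene bromide
Conditions: 17, NaH, THF, 0 °C; then 15, 0 °C to rt
Reagents that add atoms: none
Why: Horner–Wadsworth–Emmons olefination, in which the preformed benzylic phosphonate anion (no excess base near the C3–H) should give the (E)-stilbene under the usual thermodynamic control.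

**Step 13**
Reactants: 18 (E)-stilbene bromide
Product: 20 ring-B benzaldehyde, via aryllithium 19 (not isolated)
Conditions: t-BuLi (2.0 equiv), THF, −78 °C; DMF; aq NH4Cl
Reagents that add atoms: N,N-dimethylformamide CN(C)C=O
Why: Bromine–lithium exchange, which is faster at −78 °C than attack on the stilbene or on the benzylic ether positions, followed by formylation with DMF.

**Step 14**
Reactants: 20 ring-B benzaldehyde
Product: 21 ring-B salicylaldehyde
Conditions: MgBr2·OEt2 (3 equiv), toluene–Et2O, rt to 50 °C; aq HCl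
Reagents that add atoms: none
Why: The same chelation-controlled debenzylation as in step 2, in which only the ether ortho to the new aldehyde can bind MgBr2 and is cleaved.

**Step 15**
Reactants: 21 ring-B salicylaldehyde
Product: 22 ring-B salicylaldehyde tert-butyl carbonate
Conditions: Boc2O, DMAP (cat.), i-Pr2NEt, CH2Cl2, 0 °C to rt
Reagents that add atoms: di-tert-butyl dicarbonate CC(C)(C)OC(=O)OC(=O)OC(C)(C)C
Why: DMAP-catalysed O-acylation of the phenol, which installs the carbonate that later triggers ortho-quinone methide formation.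

**Step 16**
Reactants: 23 (1R,4R,5R)-isothiocineole; 4 4-(benzyloxy)benzyl bromide
Product: 24 S-[4-(benzyloxy)benzyl]isothiocineolium tetrafluoroborate
Conditions: NaBF4, CH2Cl2–H2O, rt
Reagents that add atoms: sodium tetrafluoroborate [Na+].F[B-](F)(F)F
Why: S-alkylation of the sulfide by the benzylic bromide with anion exchange, expected on the less hindered lone pair and so to give one sulfonium epimer.

**Step 17**
Reactants: 12 (2R,3R)-trans-dihydrobenzofuran bromide; 22 ring-B salicylaldehyde tert-butyl carbonate; 24 sulfonium salt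
Product: 30 decabenzyl ether of the target, via aryllithium 25 (not isolated), via lithium phenoxide carbonate 26 (not isolated), via ortho-quinone methide 27 (not isolated), via sulfonium ylide 28 (not isolated), via betaine 29 (not isolated)
Conditions: 12, t-BuLi (2.0 equiv), THF, −78 °C; cannulate into 22 (1.1 equiv), THF, −78 to 0 °C; recool to −78 °C; 28 [from 24 (1.5 equiv), LiN(SiMe3)2, THF, −78 °C]; −78 to 0 °C; aq NH4Cl
Reagents that add atoms: none
Why: Proposed new method: aryllithium 25 adds to the aldehyde of 22, the tert-butoxycarbonyl group shifts from the phenolic to the benzylic oxygen (26) and the phenoxide expels tert-butyl carbonate on warming to give ortho-quinone methide 27, whose exocyclic carbon (the future C3 of ring B) takes up the benzylidene carbon of ylide 28 in a 1,4-addition that rearomatises ring B to phenoxide betaine 29, and the phenoxide then displaces the sulfide at the future C2 with inversion. The closest known reaction types are the generation of ortho-quinone methides from O-Boc salicylaldehydes and organometallic reagents, the [4+1] annulation of ortho-quinone methides with carbonyl-stabilised sulfonium ylides to trans-2,3-dihydrobenzofurans, and the asymmetric benzylidene transfer from isothiocineole-derived ylides to aldehydes and imines; the untested part is the use of a chiral, aryl-stabilised ylide on an ortho-quinone methide. Ring B closes by a 5-exo-tet O-alkylation after the intermolecular C–C bond formation, which makes the whole a formal [4+1] annulation. C2 should be controlled by the sulfide, which exposes one face of the ylide carbon, and C3 should follow because the addition is expected to pass through the staggered arrangement with the two aryl groups anti and the sulfonium group anti to the quinoid ring, which is also the conformer that closes to the trans ring. The step needs reagent control strong enough to override the ring-C and ring-D units that flank the methide, 1,4- over 1,2-addition (secured by the gain in aromaticity), and no second addition of 25 to 27 (secured by using 25 as the limiting reagent, by its consumption at −78 °C before the lithium phenoxide eliminates on warming, and by the crowding at the methide carbon).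

**Step 18**
Reactants: 30 decabenzyl ether of the target
Product: 31 target tetramer
Conditions: BCl3, pentamethylbenzene, CH2Cl2, −78 °C; MeOH quench at −78 °C
Reagents that add atoms: none
Why: Lewis-acid cleavage of the ten aryl benzyl ethers with pentamethylbenzene as a non-basic trap for the benzyl cation at low temperature, conditions under which stilbene double bonds and 2-aryl-2,3-dihydrobenzofurans are expected to survive.

**Compound list**

1 | 1,3-bis(benzyloxy)-5-bromobenzene | Brc1cc(OCc2ccccc2)cc(OCc2ccccc2)c1 | starting material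
2 | 2,4-bis(benzyloxy)-6-bromobenzaldehyde | O=Cc1c(Br)cc(OCc2ccccc2)cc1OCc1ccccc1 | intermediate
3 | 4-(benzyloxy)-2-bromo-6-hydroxybenzaldehyde | O=Cc1c(O)cc(OCc2ccccc2)cc1Br | intermediate
4 | 4-(benzyloxy)benzyl bromide | BrCc1ccc(OCc2ccccc2)cc1 | starting material
5 | 4-(benzyloxy)-2-{[4-(benzyloxy)phenyl]methoxy}-6-bromobenzaldehyde | O=Cc1c(Br)cc(OCc2ccccc2)cc1OCc1ccc(OCc2ccccc2)cc1 | intermediate
6 | [3,5-bis(benzyloxy)phenyl]magnesium bromide | Br[Mg]c1cc(OCc2ccccc2)cc(OCc2ccccc2)c1 | intermediate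
7 | racemic [4-(benzyloxy)-2-{[4-(benzyloxy)phenyl]methoxy}-6-bromophenyl][3,5-bis(benzyloxy)phenyl]methanol | OC(c1cc(OCc2ccccc2)cc(OCc2ccccc2)c1)c1c(Br)cc(OCc2ccccc2)cc1OCc1ccc(OCc2ccccc2)cc1 | intermediate
8 | [4-(benzyloxy)-2-{[4-(benzyloxy)phenyl]methoxy}-6-bromophenyl][3,5-bis(benzyloxy)phenyl]methanone | O=C(c1cc(OCc2ccccc2)cc(OCc2ccccc2)c1)c1c(Br)cc(OCc2ccccc2)cc1OCc1ccc(OCc2ccccc2)cc1 | intermediate
9 | hydrazone of 8 (C=N–NH2, either geometry) | NN=C(c1cc(OCc2ccccc2)cc(OCc2ccccc2)c1)c1c(Br)cc(OCc2ccccc2)cc1OCc1ccc(OCc2ccccc2)cc1 | intermediate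
10 | [4-(benzyloxy)-2-{[4-(benzyloxy)phenyl]methoxy}-6-bromophenyl][3,5-bis(benzyloxy)phenyl]diazomethane | [N-]=[N+]=C(c1cc(OCc2ccccc2)cc(OCc2ccccc2)c1)c1c(Br)cc(OCc2ccccc2)cc1OCc1ccc(OCc2ccccc2)cc1 | intermediate
11 | (2S,3R)-6-(benzyloxy)-2-[4-(benzyloxy)phenyl]-3-[3,5-bis(benzyloxy)phenyl]-4-bromo-2,3-dihydro-1-benzofuran (cis) | Brc1cc(OCc9ccccc9)cc2c1[C@@H](c1cc(OCc9ccccc9)cc(OCc9ccccc9)c1)[C@@H](c1ccc(OCc9ccccc9)cc1)O2 | intermediate
12 | (2R,3R)-6-(benzyloxy)-2-[4-(benzyloxy)phenyl]-3-[3,5-bis(benzyloxy)phenyl]-4-bromo-2,3-dihydro-1-benzofuran (trans) | Brc1cc(OCc9ccccc9)cc2c1[C@@H](c1cc(OCc9ccccc9)cc(OCc9ccccc9)c1)[C@H](c1ccc(OCc9ccccc9)cc1)O2 | intermediate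
13 | 4-(bromomagnesio) analogue of 12 (MgBr in place of Br) | Br[Mg]c1cc(OCc9ccccc9)cc2c1[C@@H](c1cc(OCc9ccccc9)cc(OCc9ccccc9)c1)[C@H](c1ccc(OCc9ccccc9)cc1)O2 | intermediate
14 | (2R,3R)-6-(benzyloxy)-2-[4-(benzyloxy)phenyl]-3-[3,5-bis(benzyloxy)phenyl]-2,3-dihydro-1-benzofuran-4-carbaldehyde | O=Cc1cc(OCc9ccccc9)cc2c1[C@@H](c1cc(OCc9ccccc9)cc(OCc9ccccc9)c1)[C@H](c1ccc(OCc9ccccc9)cc1)O2 | intermediate
15 | (2R,3S)-6-(benzyloxy)-2-[4-(benzyloxy)phenyl]-3-[3,5-bis(benzyloxy)-2-bromophenyl]-2,3-dihydro-1-benzofuran-4-carbaldehyde (same spatial arrangement as 14; the C3 descriptor changes because of the bromine) | O=Cc1cc(OCc9ccccc9)cc2c1[C@@H](c1c(Br)c(OCc9ccccc9)cc(OCc9ccccc9)c1)[C@H](c1ccc(OCc9ccccc9)cc1)O2 | intermediate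
16 | 3,4-bis(benzyloxy)benzyl chloride | ClCc1ccc(OCc2ccccc2)c(OCc2ccccc2)c1 | starting material
17 | diethyl {[3,4-bis(benzyloxy)phenyl]methyl}phosphonate | CCOP(=O)(OCC)Cc1ccc(OCc2ccccc2)c(OCc2ccccc2)c1 | intermediate
18 | (2R,3S)-6-(benzyloxy)-2-[4-(benzyloxy)phenyl]-3-[3,5-bis(benzyloxy)-2-bromophenyl]-4-{(E)-2-[3,4-bis(benzyloxy)phenyl]ethenyl}-2,3-dihydro-1-benzofuran | c9ccccc9COc1cc(OCc9ccccc9)cc([C@@H]4c5c(/C=C/c6ccc(OCc9ccccc9)c(OCc9ccccc9)c6)cc(OCc9ccccc9)cc5O[C@H]4c4ccc(OCc9ccccc9)cc4)c1Br | intermediate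
19 | 2-lithio analogue of 18 (Li in place of the aryl Br) | c9ccccc9COc1cc(OCc9ccccc9)cc([C@@H]4c5c(/C=C/c6ccc(OCc9ccccc9)c(OCc9ccccc9)c6)cc(OCc9ccccc9)cc5O[C@H]4c4ccc(OCc9ccccc9)cc4)c1[Li] | intermediate
20 | 2,4-bis(benzyloxy)-6-[(2R,3R)-6-(benzyloxy)-2-[4-(benzyloxy)phenyl]-4-{(E)-2-[3,4-bis(benzyloxy)phenyl]ethenyl}-2,3-dihydro-1-benzofuran-3-yl]benzaldehyde | c9ccccc9COc1cc(OCc9ccccc9)cc([C@@H]4c5c(/C=C/c6ccc(OCc9ccccc9)c(OCc9ccccc9)c6)cc(OCc9ccccc9)cc5O[C@H]4c4ccc(OCc9ccccc9)cc4)c1C=O | intermediate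
21 | 4-(benzyloxy)-2-hydroxy-6-[the (2R,3R)-benzofuran-3-yl unit of 20]benzaldehyde | Oc1cc(OCc9ccccc9)cc([C@@H]4c5c(/C=C/c6ccc(OCc9ccccc9)c(OCc9ccccc9)c6)cc(OCc9ccccc9)cc5O[C@H]4c4ccc(OCc9ccccc9)cc4)c1C=O | intermediate
22 | 5-(benzyloxy)-2-formyl-3-[the (2R,3R)-benzofuran-3-yl unit of 20]phenyl tert-butyl carbonate | CC(C)(C)OC(=O)Oc1cc(OCc9ccccc9)cc([C@@H]4c5c(/C=C/c6ccc(OCc9ccccc9)c(OCc9ccccc9)c6)cc(OCc9ccccc9)cc5O[C@H]4c4ccc(OCc9ccccc9)cc4)c1C=O | intermediate
23 | (1R,4R,5R)-4,7,7-trimethyl-6-thiabicyclo[3.2.1]octane (isothiocineole) | C[C@@H]1CC[C@@H]2C[C@H]1SC2(C)C | starting material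
24 | (1R,4R,5R)-6-{[4-(benzyloxy)phenyl]methyl}-4,7,7-trimethyl-6-thiabicyclo[3.2.1]octan-6-ium tetrafluoroborate (one sulfonium epimer expected, benzyl on the less hindered face; sulfur descriptor left open) | C[C@@H]1CC[C@@H]2C[C@H]1[S+](Cc1ccc(OCc3ccccc3)cc1)C2(C)C.F[B-](F)(F)F | intermediate
25 | 4-lithio analogue of 12 (Li in place of Br) | [Li]c1cc(OCc9ccccc9)cc2c1[C@@H](c1cc(OCc9ccccc9)cc(OCc9ccccc9)c1)[C@H](c1ccc(OCc9ccccc9)cc1)O2 | intermediate
26 | lithium phenoxide of the Boc-transfer adduct: ring-B phenoxide whose ortho carbon carries CH(OCO2t-Bu) bonded to C4 of the ring-D unit (carbinol carbon as both epimers) | [Li+].[O-]c1cc(OCc9ccccc9)cc([C@@H]4c5c(/C=C/c6ccc(OCc9ccccc9)c(OCc9ccccc9)c6)cc(OCc9ccccc9)cc5O[C@H]4c4ccc(OCc9ccccc9)cc4)c1C(OC(=O)OC(C)(C)C)c2cc(OCc9ccccc9)cc3c2[C@@H](c2cc(OCc9ccccc9)cc(OCc9ccccc9)c2)[C@H](c2ccc(OCc9ccccc9)cc2)O3 | intermediate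
27 | ortho-quinone methide: 3-(benzyloxy)-6-[(ring-D aryl)methylidene]cyclohexa-2,4-dien-1-one carrying the ring-C unit at C5 (exocyclic geometry open) | O=C1C=C(OCc9ccccc9)C=C([C@@H]4c5c(/C=C/c6ccc(OCc9ccccc9)c(OCc9ccccc9)c6)cc(OCc9ccccc9)cc5O[C@H]4c4ccc(OCc9ccccc9)cc4)C1=Cc2cc(OCc9ccccc9)cc3c2[C@@H](c2cc(OCc9ccccc9)cc(OCc9ccccc9)c2)[C@H](c2ccc(OCc9ccccc9)cc2)O3 | intermediate
28 | sulfonium ylide of 24 (carbanion at the benzylic carbon) | C[C@@H]1CC[C@@H]2C[C@H]1[S+]([CH-]c1ccc(OCc9ccccc9)cc1)C2(C)C | intermediate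
29 | betaine: ring-B phenoxide whose ortho carbon carries C3 (ring-D aryl, H), bonded to the sulfonium-bearing CH(4-benzyloxyphenyl) | C[C@@H]1CC[C@@H]2C[C@H]1[S+](C2(C)C)[C@@H](c1ccc(OCc9ccccc9)cc1)[C@@H](c2cc(OCc9ccccc9)cc3c2[C@@H](c2cc(OCc9ccccc9)cc(OCc9ccccc9)c2)[C@H](c2ccc(OCc9ccccc9)cc2)O3)c3c([O-])cc(OCc9ccccc9)cc3[C@@H]4c5c(/C=C/c6ccc(OCc9ccccc9)c(OCc9ccccc9)c6)cc(OCc9ccccc9)cc5O[C@H]4c4ccc(OCc9ccccc9)cc4 | intermediate
30 | decabenzyl ether of the target: ring B (2S,3S), ring C (2R,3R), ring D (2R,3R), (E)-alkene | c9ccccc9COc1ccc([C@H]2Oc3cc(OCc9ccccc9)cc([C@@H]4c5c(/C=C/c6ccc(OCc9ccccc9)c(OCc9ccccc9)c6)cc(OCc9ccccc9)cc5O[C@H]4c4ccc(OCc9ccccc9)cc4)c3[C@@H]2c2cc(OCc9ccccc9)cc3c2[C@@H](c2cc(OCc9ccccc9)cc(OCc9ccccc9)c2)[C@H](c2ccc(OCc9ccccc9)cc2)O3)cc1 | intermediate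
31 | CNP0099535.1: ring B (2S,3S)-6-hydroxy-2-(4-hydroxyphenyl)-dihydrobenzofuran carrying at C3 the C4 of ring D [(2R,3R)-3-(3,5-dihydroxyphenyl)-6-hydroxy-2-(4-hydroxyphenyl)] and at C4 the C3 of ring C [(2R,3R)-4-[(E)-3,4-dihydroxystyryl]-6-hydroxy-2-(4-hydroxyphenyl)] | Oc1ccc([C@H]2Oc3cc(O)cc([C@@H]4c5c(/C=C/c6ccc(O)c(O)c6)cc(O)cc5O[C@H]4c4ccc(O)cc4)c3[C@@H]2c2cc(O)cc3c2[C@@H](c2cc(O)cc(O)c2)[C@H](c2ccc(O)cc2)O3)cc1 | target

**Step count and risks**

Total steps: 18. Longest linear sequence: 16 (steps 1–10, 12–15, 17, 18).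

Steps most likely to fail:

Step 17 (proposed new method). The ylide may add to the crowded methide with poor facial discrimination, or the ortho-quinone methide may be lost to self-condensation before the ylide arrives. The fallback uses known chemistry, the carbene C–H insertion of steps 6–8 applied to ring B; it sets out from 21 and 12 and comes back at 30. Phenol 21 is alkylated with 4 (K2CO3, DMF) to give ether aldehyde F1. Aryllithium 25 (from 12 and t-BuLi) is added to give diaryl carbinol F2, and Dess–Martin periodinane gives diaryl ketone F3. Hydrazine gives hydrazone F4, and MnO2 gives diaryldiazomethane F5. With Rh2(S-PTAD)4, the mirror-image catalyst of step 7, the carbene should insert into the ArO–CH2–Ar bond to give cis ring-B compound F6. CF3CO2H at low temperature should then equilibrate C2 and give 30.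

Step 6. The condensation may stall because the carbonyl group is shielded by two ortho substituents, or azine formation may compete. The fallback installs the C=N bond by carbon–carbon bond formation instead of condensation; it sets out from 5 and comes back at 9. Iodine (I2) and aqueous ammonia convert aldehyde 5 into nitrile F7. Grignard reagent 6 (CuBr·SMe2 as catalyst, THF, reflux) adds to the nitrile, and a methanol quench gives N–H ketimine F8. Transimination with anhydrous hydrazine in ethanol then gives 9.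

Step 10. Bromination may be divided between the position next to the ring junction and other activated positions, or run on to double bromination. The fallback replaces halogenation and lithiation by a self-limiting formylation; it sets out from 14 and comes back at 21, by-passing 15, 18 and 20. Vilsmeier–Haack formylation of 14 (POCl3, DMF), a weaker electrophile that deactivates the ring after one substitution, gives dialdehyde F9. MgBr2·OEt2 cleaves the benzyl ether ortho to the new formyl group to give hydroxy dialdehyde F10. The sodium salt of 17 (NaH, 2.2 equiv) should olefinate only the benzofuran-4-carbaldehyde, because the salicylaldehyde is held as its unreactive phenoxide, and so gives 21.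

**Further compounds**

F1 | step 17 | 4-(benzyloxy)-2-{[4-(benzyloxy)phenyl]methoxy}-6-[the (2R,3R)-benzofuran-3-yl unit of 20]benzaldehyde | c9ccccc9COc8ccc(COc1cc(OCc9ccccc9)cc([C@@H]4c5c(/C=C/c6ccc(OCc9ccccc9)c(OCc9ccccc9)c6)cc(OCc9ccccc9)cc5O[C@H]4c4ccc(OCc9ccccc9)cc4)c1C=O)cc8
F2 | step 17 | diaryl carbinol from 25 and F1 (carbinol carbon as both epimers) | c9ccccc9COc8ccc(COc1cc(OCc9ccccc9)cc([C@@H]4c5c(/C=C/c6ccc(OCc9ccccc9)c(OCc9ccccc9)c6)cc(OCc9ccccc9)cc5O[C@H]4c4ccc(OCc9ccccc9)cc4)c1C(O)c2cc(OCc9ccccc9)cc3c2[C@@H](c2cc(OCc9ccccc9)cc(OCc9ccccc9)c2)[C@H](c2ccc(OCc9ccccc9)cc2)O3)cc8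
F3 | step 17 | diaryl ketone from F2 | c9ccccc9COc8ccc(COc1cc(OCc9ccccc9)cc([C@@H]4c5c(/C=C/c6ccc(OCc9ccccc9)c(OCc9ccccc9)c6)cc(OCc9ccccc9)cc5O[C@H]4c4ccc(OCc9ccccc9)cc4)c1C(=O)c2cc(OCc9ccccc9)cc3c2[C@@H](c2cc(OCc9ccccc9)cc(OCc9ccccc9)c2)[C@H](c2ccc(OCc9ccccc9)cc2)O3)cc8
F4 | step 17 | hydrazone of F3 | c9ccccc9COc8ccc(COc1cc(OCc9ccccc9)cc([C@@H]4c5c(/C=C/c6ccc(OCc9ccccc9)c(OCc9ccccc9)c6)cc(OCc9ccccc9)cc5O[C@H]4c4ccc(OCc9ccccc9)cc4)c1C(=NN)c2cc(OCc9ccccc9)cc3c2[C@@H](c2cc(OCc9ccccc9)cc(OCc9ccccc9)c2)[C@H](c2ccc(OCc9ccccc9)cc2)O3)cc8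
F5 | step 17 | diaryldiazomethane from F4 | c9ccccc9COc8ccc(COc1cc(OCc9ccccc9)cc([C@@H]4c5c(/C=C/c6ccc(OCc9ccccc9)c(OCc9ccccc9)c6)cc(OCc9ccccc9)cc5O[C@H]4c4ccc(OCc9ccccc9)cc4)c1C(=[N+]=[N-])c2cc(OCc9ccccc9)cc3c2[C@@H](c2cc(OCc9ccccc9)cc(OCc9ccccc9)c2)[C@H](c2ccc(OCc9ccccc9)cc2)O3)cc8
F6 | step 17 | C2 epimer of 30 in ring B (ring B (2R,3S), cis) | c9ccccc9COc1ccc([C@@H]2Oc3cc(OCc9ccccc9)cc([C@@H]4c5c(/C=C/c6ccc(OCc9ccccc9)c(OCc9ccccc9)c6)cc(OCc9ccccc9)cc5O[C@H]4c4ccc(OCc9ccccc9)cc4)c3[C@@H]2c2cc(OCc9ccccc9)cc3c2[C@@H](c2cc(OCc9ccccc9)cc(OCc9ccccc9)c2)[C@H](c2ccc(OCc9ccccc9)cc2)O3)cc1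
F7 | step 6 | 4-(benzyloxy)-2-{[4-(benzyloxy)phenyl]methoxy}-6-bromobenzonitrile | N#Cc1c(Br)cc(OCc2ccccc2)cc1OCc1ccc(OCc2ccccc2)cc1
F8 | step 6 | N–H ketimine of 8 | N=C(c1cc(OCc2ccccc2)cc(OCc2ccccc2)c1)c1c(Br)cc(OCc2ccccc2)cc1OCc1ccc(OCc2ccccc2)cc1
F9 | step 10 | (2R,3R)-6-(benzyloxy)-2-[4-(benzyloxy)phenyl]-3-[3,5-bis(benzyloxy)-2-formylphenyl]-2,3-dihydro-1-benzofuran-4-carbaldehyde | O=Cc1cc(OCc9ccccc9)cc2c1[C@@H](c1c(C=O)c(OCc9ccccc9)cc(OCc9ccccc9)c1)[C@H](c1ccc(OCc9ccccc9)cc1)O2
F10 | step 10 | (2R,3R)-6-(benzyloxy)-2-[4-(benzyloxy)phenyl]-3-[5-(benzyloxy)-2-formyl-3-hydroxyphenyl]-2,3-dihydro-1-benzofuran-4-carbaldehyde | O=Cc1cc(OCc9ccccc9)cc2c1[C@@H](c1c(C=O)c(O)cc(OCc9ccccc9)c1)[C@H](c1ccc(OCc9ccccc9)cc1)O2
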